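**Plan**
- Cuts: in the dihydrobenzofuran the C2–C3 bond (carbenoid C–H insertion) and the O–CH2Ar ether; in furofuran ring B (C5–C6–O7–C8–C1) the O7–C6 bond and the C6–aryl bond; in ring A (C1–C2–O3–C4–C5, carrying the benzofuranyl group) the benzylic O3–C2 bond, traced back to a cyclopropane C–C bond.
- Enabling feature: in ring A the aryl-bearing C2 (donor) and the ring-fusion carbon C5, which carries both O3–C4H2 and C6 (acceptor, ester level), are 1,3-related through C1. C2–C1–C5 can therefore be folded into a donor–acceptor cyclopropane whose C4 hydroxymethyl oxygen re-opens it as the five-membered ring.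
- Forward order: cyclopropane → ring A by 3→5 ring expansion, with ring B formed at lactone level in the same step → lactol → aryl Grignard → ring B by SN1 etherification → phenol release, iodination, benzyl ether, diazo ester → dihydrobenzofuran by C–H insertion → reduction, debenzylation.
- Stereochemistry: C1 is set by the prolinol organocatalyst and relays to C2, C5 and C6 (two exo cation captures, cis fusion by lactonisation). The two cis dihydrobenzofuran centres are set kinetically by the chiral dirhodium carboxylate.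

Key step: step 4

Remark: the dihydrobenzofuran of the target is the 2,3-cis (2S,3S) isomer, the less stable arrangement, so it is made last and afterwards meets only neutral, non-enolising conditions.

**Step 1**
Reactants: 1 coniferaldehyde; 2 allyl bromide
Product: 3 (E)-3-[4-(allyloxy)-3-methoxyphenyl]prop-2-enal
Conditions: K2CO3, acetone, reflux
Reagents that add atoms: allyl bromide, C=CCBr
Why: Williamson etherification of the phenoxide should proceed without touching the enal and installs an alkoxy group that is a strong donor and is removable later without acid.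

**Step 2**
Reactants: 3 (E)-3-[4-(allyloxy)-3-methoxyphenyl]prop-2-enal; 4 diethyl bromomalonate
Product: 5 diethyl (2R,3S)-2-formyl-3-[4-(allyloxy)-3-methoxyphenyl]cyclopropane-1,1-dicarboxylate
Conditions: (S)-2-[diphenyl(trimethylsilyloxy)methyl]pyrrolidine (20 mol %), 2,6-lutidine, CH2Cl2, 0 °C → rt
Reagents that add atoms: diethyl bromomalonate, CCOC(=O)C(Br)C(=O)OCC
Why: Michael-initiated ring closure under iminium–enamine catalysis: the malonate should add to the β-carbon on the face left open by the (S)-catalyst and the enamine then displaces bromide (3-exo-tet), placing formyl trans to aryl and fixing the formyl-bearing carbon (later C1) as R.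

**Step 3**
Reactants: 5 diethyl (2R,3S)-2-formyl-3-[4-(allyloxy)-3-methoxyphenyl]cyclopropane-1,1-dicarboxylate
Product: 7 ethyl (1R,2R,3S)-1,2-bis(hydroxymethyl)-3-[4-(allyloxy)-3-methoxyphenyl]cyclopropane-1-carboxylate, via lactone ester 6 (not isolated)
Conditions: NaBH4 (excess), EtOH, 0 °C → rt
Reagents that add atoms: none
Why: Borohydride reduction of the aldehyde, lactonisation of the alkoxide onto the cis ester and further reduction of the strained malonyl-type lactone should stop at the diol mono-ester, whose remaining ester sits on a quaternary carbon; reduction of the other carbonyl instead would converge in step 4 because C5 becomes trigonal there.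

**Step 4**
Reactants: 7 ethyl (1R,2R,3S)-1,2-bis(hydroxymethyl)-3-[4-(allyloxy)-3-methoxyphenyl]cyclopropane-1-carboxylate
Product: 9 (1R,2S,5R)-2-[4-(allyloxy)-3-methoxyphenyl]-3,7-dioxabicyclo[3.3.0]octan-6-one, via hydroxy ester 8 (not isolated)
Conditions: Sc(OTf)3 (10 mol %), ClCH2CH2Cl, 4 Å MS, rt → 50 °C
Reagents that add atoms: none
Why: Proposed new method: Sc(OTf)3 chelates the β-hydroxy ester, and the strained C(CO2Et)–C(aryl) bond, polarised by the 3,4-dialkoxyphenyl donor and the ester acceptor, ionises to a benzylic (quinone-methide-like) cation and an ester enolate; the hydroxymethyl oxygen on the enolate carbon captures the cation, so the three cyclopropane carbons plus CH2–O become ring A, and C-protonation followed by lactonisation of 8 with the other CH2OH (loss of ethanol) gives 9. The closest known reaction types are the Cloke–Wilson rearrangement of donor–acceptor cyclopropyl carbonyl compounds and the acid-mediated isomerisation of 2-arylcyclopropane-1,1-diesters to γ-aryl-γ-butyrolactones; here an sp3 hydroxyl oxygen instead of a carbonyl oxygen closes the ring, which delivers ring A saturated and at the right oxidation level. Ring A closes 5-exo-trig on the exocyclic benzylic cation (a concerted backside displacement is impossible because the nucleophile hangs on the departing carbon, so the path is SN1), and the lactone closes 5-exo-trig by acyl substitution. C1 is untouched and relays to the other two centres: C2 should form with the aryl group anti to the neighbouring CH2OH (trans, exo), as in quinone-methide closures to furofurans, and C5 should be protonated anti to that CH2OH and is locked because only the cis hydroxy ester can lactonise to the cis-fused bicycle. The step needs cation capture by the C4 hydroxyl (five-membered ring) and not by the C8 hydroxyl (oxetane) or the ester carbonyl oxygen (reversible), and ionisation of the donor–acceptor bond and not of a cyclopropylcarbinyl C–O bond; ring size, the chelating Lewis acid and the aprotic medium should secure this.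

**Step 5**
Reactants: 9 (1R,2S,5R)-2-[4-(allyloxy)-3-methoxyphenyl]-3,7-dioxabicyclo[3.3.0]octan-6-one
Product: 10 (1R,2S,5R)-2-[4-(allyloxy)-3-methoxyphenyl]-3,7-dioxabicyclo[3.3.0]octan-6-ol (lactol, both anomers)
Conditions: i-Bu2AlH (1.1 equiv), CH2Cl2, −78 °C
Reagents that add atoms: none
Why: Partial reduction of a γ-lactone to the lactol should stop at the tetrahedral aluminate at low temperature, leaving the allyl ether and the benzylic ether untouched.

**Step 6**
Reactants: 11 4-bromo-2,6-dimethoxyphenol; 12 benzyl bromide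
Product: 13 2-(benzyloxy)-5-bromo-1,3-dimethoxybenzene
Conditions: K2CO3, DMF, rt
Reagents that add atoms: benzyl bromide, BrCc1ccccc1
Why: Williamson benzylation of the hindered phenoxide gives the protected syringyl bromide for metalation.

**Step 7**
Reactants: 10 lactol; 13 2-(benzyloxy)-5-bromo-1,3-dimethoxybenzene
Product: 15 [(2S,3R,4R)-2-[4-(allyloxy)-3-methoxyphenyl]-4-{[4-(benzyloxy)-3,5-dimethoxyphenyl](hydroxy)methyl}tetrahydrofuran-3-yl]methanol (both carbinol epimers), via Grignard reagent 14 (not isolated)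
Conditions: Mg, THF, reflux; then 10, THF, 0 °C → rt (3 equiv of 14)
Reagents that add atoms: [4-(benzyloxy)-3,5-dimethoxyphenyl]magnesium bromide 14 (from 13), COc1cc([Mg]Br)cc(OC)c1OCc1ccccc1
Why: Grignard addition to the open hydroxy-aldehyde form of the lactol (the first equivalent deprotonates it) gives the 1,4-diol; the configuration of the new carbinol does not matter because step 8 passes through its cation.

**Step 8**
Reactants: 15 diol
Product: 16 (1R,2S,5R,6S)-2-[4-(allyloxy)-3-methoxyphenyl]-6-[4-(benzyloxy)-3,5-dimethoxyphenyl]-3,7-dioxabicyclo[3.3.0]octane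
Conditions: camphor-10-sulfonic acid (10 mol %), CH2Cl2, 4 Å MS, 0 °C → rt
Reagents that add atoms: none
Why: SN1 cyclodehydration through the 4-alkoxy-3,5-dimethoxybenzylic cation: 5-exo-trig capture by the primary hydroxyl should place the aryl group exo (trans to the ring-fusion substituent) from either carbinol epimer, the biomimetic quinone-methide-type closure of furofurans.

**Step 9**
Reactants: 16 allyl ether
Product: 17 4-{(1R,2S,5R,6S)-6-[4-(benzyloxy)-3,5-dimethoxyphenyl]-3,7-dioxabicyclo[3.3.0]octan-2-yl}-2-methoxyphenol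
Conditions: Pd(PPh3)4 (5 mol %), morpholine, THF, rt
Reagents that add atoms: none
Why: Tsuji–Trost deallylation (π-allyl complex from zerovalent palladium, morpholine as allyl acceptor) frees the phenol under neutral conditions; benzyl ethers and the furofuran are inert.

**Step 10**
Reactants: 17 phenol
Product: 18 2-iodo-6-methoxy-4-{(1R,2S,5R,6S)-6-[4-(benzyloxy)-3,5-dimethoxyphenyl]-3,7-dioxabicyclo[3.3.0]octan-2-yl}phenol
Conditions: N-iodosuccinimide (1.05 equiv), DMF, 0 °C
Reagents that add atoms: N-iodosuccinimide, O=C1CCC(=O)N1I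
Why: Electrophilic aromatic iodination should go ortho to the free hydroxyl (para is blocked), the phenol ring being far more activated than the aryl ethers, and no acid is present to ionise the benzylic ethers.

**Step 11**
Reactants: 18 iodophenol; 19 [4-(benzyloxy)-3-methoxyphenyl]methanol
Product: 20 (1R,2S,5R,6S)-2-{4-[(4-(benzyloxy)-3-methoxybenzyl)oxy]-3-iodo-5-methoxyphenyl}-6-[4-(benzyloxy)-3,5-dimethoxyphenyl]-3,7-dioxabicyclo[3.3.0]octane
Conditions: PPh3, DIAD, THF, 0 °C → rt
Reagents that add atoms: [4-(benzyloxy)-3-methoxyphenyl]methanol, COc1cc(CO)ccc1OCc1ccccc1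
Why: Mitsunobu etherification of the acidic, hindered phenol with a primary benzylic alcohol installs under neutral conditions the O–CH2Ar unit whose CH2 becomes C2 of the dihydrobenzofuran.

**Step 12**
Reactants: 20 aryl iodide; 21 ethyl diazoacetate
Product: 22 ethyl 2-diazo-2-{2-[(4-(benzyloxy)-3-methoxybenzyl)oxy]-3-methoxy-5-[(1R,2S,5R,6S)-6-(4-(benzyloxy)-3,5-dimethoxyphenyl)-3,7-dioxabicyclo[3.3.0]octan-2-yl]phenyl}acetate
Conditions: Pd(PPh3)4 (5 mol %), Ag2CO3 (0.5 equiv), Et3N, toluene, rt
Reagents that add atoms: ethyl diazoacetate, CCOC(=O)C=[N+]=[N-]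
Why: Palladium-catalysed cross-coupling of an aryl iodide with the C–H bond of a diazo ester keeps the diazo group and should give the aryldiazoacetate directly at room temperature.

**Step 13**
Reactants: 22 aryldiazoacetate
Product: 23 ethyl (2S,3R)-2-[4-(benzyloxy)-3-methoxyphenyl]-5-[(1R,2S,5R,6S)-6-(4-(benzyloxy)-3,5-dimethoxyphenyl)-3,7-dioxabicyclo[3.3.0]octan-2-yl]-7-methoxy-2,3-dihydro-1-benzofuran-3-carboxylate (2,3-cis)
Conditions: Rh2(R-PTTL)4 [dirhodium tetrakis(N-phthaloyl-(R)-tert-leucinate)] (2 mol %), toluene, −60 °C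
Reagents that add atoms: none
Why: Rhodium-carbenoid intramolecular 1,5 C–H insertion into the O–CH2Ar bond (activated by oxygen and the electron-rich arene) is concerted and kinetically cis-selective with phthaloyl-tert-leucinate catalysts; the R catalyst is the antipode expected to give the (2S,3R) ester, independent of the remote furofuran centres, and the low temperature avoids epimerisation to trans.

**Step 14**
Reactants: 23 cis ester
Product: 24 [(2S,3S)-2-[4-(benzyloxy)-3-methoxyphenyl]-5-[(1R,2S,5R,6S)-6-(4-(benzyloxy)-3,5-dimethoxyphenyl)-3,7-dioxabicyclo[3.3.0]octan-2-yl]-7-methoxy-2,3-dihydro-1-benzofuran-3-yl]methanol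
Conditions: i-Bu2AlH (3 equiv), CH2Cl2, −78 °C
Reagents that add atoms: none
Why: Ester reduction by the non-basic aluminium hydride at low temperature should outrun enolisation, so the epimerisable cis centre next to the ester is kept.

**Step 15**
Reactants: 24 dibenzyl ether
Product: 25 CNP0126146.1 (target)
Conditions: H2 (1 atm), Pd/C, EtOAc, rt, monitored and stopped at full debenzylation
Reagents that add atoms: none
Why: Hydrogenolysis of the two primary aryl benzyl ethers is neutral, so no phenoxide or acid can open the cis ring through a quinone methide, and it should be much faster than cleavage of the secondary cyclic benzylic ethers.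

**Compound list**
1 | coniferaldehyde, (E)-3-(4-hydroxy-3-methoxyphenyl)prop-2-enal | COc1cc(/C=C/C=O)ccc1O | starting material
2 | allyl bromide | C=CCBr | starting material
3 | (E)-3-[4-(allyloxy)-3-methoxyphenyl]prop-2-enal | COc1cc(/C=C/C=O)ccc1OCC=C | intermediate
4 | diethyl bromomalonate | CCOC(=O)C(Br)C(=O)OCC | starting material
5 | diethyl (2R,3S)-2-formyl-3-[4-(allyloxy)-3-methoxyphenyl]cyclopropane-1,1-dicarboxylate (formyl trans to aryl) | CCOC(=O)C1(C(=O)OCC)[C@H](C=O)[C@H]1c1ccc(OCC=C)c(OC)c1 | intermediate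
6 | ethyl (1S,5R,6S)-6-[4-(allyloxy)-3-methoxyphenyl]-2-oxo-3-oxabicyclo[3.1.0]hexane-1-carboxylate | CCOC(=O)[C@@]12C(=O)OC[C@@H]1[C@H]2c1ccc(OCC=C)c(OC)c1 | intermediate (not isolated)
7 | ethyl (1R,2R,3S)-1,2-bis(hydroxymethyl)-3-[4-(allyloxy)-3-methoxyphenyl]cyclopropane-1-carboxylate (the two CH2OH cis, aryl on the other face) | CCOC(=O)[C@@]1(CO)[C@H](CO)[C@H]1c1ccc(OCC=C)c(OC)c1 | intermediate
8 | ethyl (3R,4R,5S)-5-[4-(allyloxy)-3-methoxyphenyl]-4-(hydroxymethyl)tetrahydrofuran-3-carboxylate | CCOC(=O)[C@H]1CO[C@H](c2ccc(OCC=C)c(OC)c2)[C@H]1CO | intermediate (not isolated)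
9 | (1R,2S,5R)-2-[4-(allyloxy)-3-methoxyphenyl]-3,7-dioxabicyclo[3.3.0]octan-6-one (cis-fused, aryl exo) | O=C1OC[C@H]2[C@@H]1CO[C@@H]2c1ccc(OCC=C)c(OC)c1 | intermediate
10 | (1R,2S,5R)-2-[4-(allyloxy)-3-methoxyphenyl]-3,7-dioxabicyclo[3.3.0]octan-6-ol (anomers) | OC1OC[C@H]2[C@@H]1CO[C@@H]2c1ccc(OCC=C)c(OC)c1 | intermediate
11 | 4-bromo-2,6-dimethoxyphenol | COc1cc(Br)cc(OC)c1O | starting material
12 | benzyl bromide | BrCc1ccccc1 | starting material
13 | 2-(benzyloxy)-5-bromo-1,3-dimethoxybenzene | COc1cc(Br)cc(OC)c1OCc1ccccc1 | intermediate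
14 | [4-(benzyloxy)-3,5-dimethoxyphenyl]magnesium bromide | COc1cc([Mg]Br)cc(OC)c1OCc1ccccc1 | intermediate (not isolated)
15 | [(2S,3R,4R)-2-[4-(allyloxy)-3-methoxyphenyl]-4-{[4-(benzyloxy)-3,5-dimethoxyphenyl](hydroxy)methyl}tetrahydrofuran-3-yl]methanol (carbinol epimers) | OC[C@@H]1[C@@H](c2ccc(OCC=C)c(OC)c2)OC[C@@H]1C(O)c1cc(OC)c(OCc2ccccc2)c(OC)c1 | intermediate
16 | (1R,2S,5R,6S)-2-[4-(allyloxy)-3-methoxyphenyl]-6-[4-(benzyloxy)-3,5-dimethoxyphenyl]-3,7-dioxabicyclo[3.3.0]octane (both aryl groups exo) | C=CCOc1ccc(cc1OC)[C@H]1OC[C@H]2[C@@H]1CO[C@@H]2c1cc(OC)c(OCc2ccccc2)c(OC)c1 | intermediate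
17 | 4-{(1R,2S,5R,6S)-6-[4-(benzyloxy)-3,5-dimethoxyphenyl]-3,7-dioxabicyclo[3.3.0]octan-2-yl}-2-methoxyphenol | COc1cc(ccc1O)[C@H]1OC[C@H]2[C@@H]1CO[C@@H]2c1cc(OC)c(OCc2ccccc2)c(OC)c1 | intermediate
18 | 2-iodo-6-methoxy-4-{(1R,2S,5R,6S)-6-[4-(benzyloxy)-3,5-dimethoxyphenyl]-3,7-dioxabicyclo[3.3.0]octan-2-yl}phenol | COc1cc(cc(I)c1O)[C@H]1OC[C@H]2[C@@H]1CO[C@@H]2c1cc(OC)c(OCc2ccccc2)c(OC)c1 | intermediate
19 | [4-(benzyloxy)-3-methoxyphenyl]methanol | COc1cc(CO)ccc1OCc1ccccc1 | starting material
20 | (1R,2S,5R,6S)-2-{4-[(4-(benzyloxy)-3-methoxybenzyl)oxy]-3-iodo-5-methoxyphenyl}-6-[4-(benzyloxy)-3,5-dimethoxyphenyl]-3,7-dioxabicyclo[3.3.0]octane | COc1cc(cc(I)c1OCc1ccc(OCc2ccccc2)c(OC)c1)[C@H]1OC[C@H]2[C@@H]1CO[C@@H]2c1cc(OC)c(OCc2ccccc2)c(OC)c1 | intermediate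
21 | ethyl diazoacetate | CCOC(=O)C=[N+]=[N-] | starting material
22 | ethyl 2-diazo-2-{2-[(4-(benzyloxy)-3-methoxybenzyl)oxy]-3-methoxy-5-[(1R,2S,5R,6S)-6-(4-(benzyloxy)-3,5-dimethoxyphenyl)-3,7-dioxabicyclo[3.3.0]octan-2-yl]phenyl}acetate | CCOC(=O)C(=[N+]=[N-])c1cc(cc(OC)c1OCc1ccc(OCc2ccccc2)c(OC)c1)[C@H]1OC[C@H]2[C@@H]1CO[C@@H]2c1cc(OC)c(OCc2ccccc2)c(OC)c1 | intermediate
23 | ethyl (2S,3R)-2-[4-(benzyloxy)-3-methoxyphenyl]-5-[(1R,2S,5R,6S)-6-(4-(benzyloxy)-3,5-dimethoxyphenyl)-3,7-dioxabicyclo[3.3.0]octan-2-yl]-7-methoxy-2,3-dihydro-1-benzofuran-3-carboxylate (2,3-cis) | COc1cc([C@H]2Oc3c(OC)cc([C@H]4OC[C@H]5[C@@H]4CO[C@@H]5c4cc(OC)c(OCc5ccccc5)c(OC)c4)cc3[C@H]2C(=O)OCC)ccc1OCc1ccccc1 | intermediate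
24 | [(2S,3S)-2-[4-(benzyloxy)-3-methoxyphenyl]-5-[(1R,2S,5R,6S)-6-(4-(benzyloxy)-3,5-dimethoxyphenyl)-3,7-dioxabicyclo[3.3.0]octan-2-yl]-7-methoxy-2,3-dihydro-1-benzofuran-3-yl]methanol (2,3-cis) | COc1cc([C@H]2Oc3c(OC)cc([C@H]4OC[C@H]5[C@@H]4CO[C@@H]5c4cc(OC)c(OCc5ccccc5)c(OC)c4)cc3[C@H]2CO)ccc1OCc1ccccc1 | intermediate
25 | CNP0126146.1, 4-{(1R,2S,5R,6S)-6-[(2S,3S)-2-(4-hydroxy-3-methoxyphenyl)-3-(hydroxymethyl)-7-methoxy-2,3-dihydro-1-benzofuran-5-yl]-3,7-dioxabicyclo[3.3.0]octan-2-yl}-2,6-dimethoxyphenol | COc1cc([C@H]2Oc3c(OC)cc([C@H]4OC[C@H]5[C@@H]4CO[C@@H]5c4cc(OC)c(O)c(OC)c4)cc3[C@H]2CO)ccc1O | target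

**Count**
Total steps: 15. Longest linear sequence: 14 (steps 1–5 and 7–15; step 6 is a one-step side branch).

**Steps most likely to fail**

Step 4 (ring expansion). The mono-ester cyclopropane may ionise sluggishly, the cation may lose the neighbouring proton instead of being captured, or C-protonation may give the trans hydroxy ester that cannot lactonise. The fallback sets out from 7 and comes back at 9, separating the two bond changes with known reactions. MgI2 in THF opens the activated cyclopropane by iodide attack at the benzylic carbon (homoconjugate addition) to give ethyl (3R)-2,3-bis(hydroxymethyl)-4-iodo-4-[4-(allyloxy)-3-methoxyphenyl]butanoate F1. K2CO3 in MeCN then closes ring A by intramolecular Williamson etherification (5-exo-tet) to hydroxy ester 8, and catalytic camphor-10-sulfonic acid in toluene lactonises 8 to 9.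

Step 12 (diazo cross-coupling). Oxidative addition at the ortho-alkoxy iodide may be slow, and palladium may strip nitrogen from the diazo product. The fallback sets out from 20 and comes back at 22. Negishi-type α-arylation with the Reformatsky reagent BrZnCH2CO2Et [Pd(dba)2, P(t-Bu)3, THF] gives ethyl 2-{2-[(4-(benzyloxy)-3-methoxybenzyl)oxy]-3-methoxy-5-[(1R,2S,5R,6S)-6-(4-(benzyloxy)-3,5-dimethoxyphenyl)-3,7-dioxabicyclo[3.3.0]octan-2-yl]phenyl}acetate F2. Regitz diazo transfer (4-acetamidobenzenesulfonyl azide, DBU, MeCN) converts it into 22.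

Step 8 (SN1 ring closure). Stereoconvergence at the new benzylic centre may be incomplete, or the acid may epimerise C2. The fallback sets out from 10 and comes back at 16, bringing the aryl group in as the nucleophile. Friedel–Crafts C-arylation of the lactol (BF3·OEt2, CH2Cl2, −78 °C) with 2,6-dimethoxyphenol, which attacks the bicyclic oxocarbenium ion through its para carbon from the convex face, gives 4-{(1R,2S,5R,6S)-6-[4-(allyloxy)-3-methoxyphenyl]-3,7-dioxabicyclo[3.3.0]octan-2-yl}-2,6-dimethoxyphenol F3 with the aryl group exo. Benzylation (12, K2CO3, DMF) gives 16.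

**Further compounds**
F1 | step 4 | ethyl (3R)-2,3-bis(hydroxymethyl)-4-iodo-4-[4-(allyloxy)-3-methoxyphenyl]butanoate (mixture at C2 and C4) | CCOC(=O)C(CO)[C@H](CO)C(I)c1ccc(OCC=C)c(OC)c1
F2 | step 12 | ethyl 2-{2-[(4-(benzyloxy)-3-methoxybenzyl)oxy]-3-methoxy-5-[(1R,2S,5R,6S)-6-(4-(benzyloxy)-3,5-dimethoxyphenyl)-3,7-dioxabicyclo[3.3.0]octan-2-yl]phenyl}acetate | CCOC(=O)Cc1cc(cc(OC)c1OCc1ccc(OCc2ccccc2)c(OC)c1)[C@H]1OC[C@H]2[C@@H]1CO[C@@H]2c1cc(OC)c(OCc2ccccc2)c(OC)c1
F3 | step 8 | 4-{(1R,2S,5R,6S)-6-[4-(allyloxy)-3-methoxyphenyl]-3,7-dioxabicyclo[3.3.0]octan-2-yl}-2,6-dimethoxyphenol | C=CCOc1ccc(cc1OC)[C@H]1OC[C@H]2[C@@H]1CO[C@@H]2c1cc(OC)c(O)c(OC)c1
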